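The runs stem from a simulated flask with constants of no real substance, noise included.

At late times the grey run read 100.5% after 2.50 d and 99.6% after 4.00 d, which is the charge within a scatter of 0.5 percentage points, so starting material was the limiting reagent. My decision was whether to change the enzyme charge after this flask, and that hung on the order asked for here.

- grey: starting material 0.18 M; gas 43 mM (held); enzyme 18 µM; the very flask that is asked about, followed so far
- flask: starting material 0.18 M; gas 43 mM (held); enzyme 18 µM

grey run (percent of the starting material charged)

| time / d | product / % |
|---|---|
| 0.333 | 29.5 |
| 0.500 | 45.7 |
| 0.833 | 75.9 |
| 1.67 | 100.6 |
| 2.50 | 100.5 |
| 4.00 | 99.6 |

(scatter of a reading: 0.5 percentage points)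

- at the start none of the gas is in solution
- no earlier run changes the charge of enzyme; that part of a forecast is a guess

- apparent order in enzyme when 50% of the starting material are converted (percent change of the rate of making product for one percent more enzyme charged)

The first and third readings of the grey run gave a line of slope 0.928 /d in fractions of the charge, and that line read a lag of 0.0151 d. I solved both ends and joined them. Suppose gas enters solution with a supply constant and is used with a use constant. A flask short of enzyme then has order one, a flask short of gas has order zero, and between them the order is φ, the supply constant over the sum of the two. Saturation holds 23.9% of the charge. The lag is one over that sum, and the slope is the saturation fraction times the two constants in series, so φ times its complement equals slope times lag over saturation, 0.0587. That has two roots, 0.0626 and 0.937, and slope and lag cannot part them. As a judgement, I took the lower as the supply share, since the second reading, which the line was not drawn through, stood 0.7 points above it, with 24.1% of the starting material left by the third reading, and I left the enzyme charge unchanged.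

The forecast stood at 0.93, with a range from 0.6 to 1.05, above my value, and it said: “The enzyme therefore controls most of the rate”.

    starting material + enzyme ⇌ starting complex (K = 12.8 /M, k = 1.01 × 10⁵ /M/h)
    second substrate + starting complex ⇌ ternary complex (K = 630 /M, k = 4.08 × 10⁵ /M/h)
    ternary complex → enzyme + product (k = 2450 /h)
    gas ⇌ second substrate, rate k4*(csat - [second substrate]) (kL = 0.174 /h)

The flask gave an order of 0.092, while product formed at 0.921 /d in fractions of the charge at 0.546 d. In my reckoning the supply share is also the fraction of saturation held in solution along the straight stretch, so the lower root puts second substrate at 1.50% of the charge and the upper root at 22.4%. The flask left that stretch behind by 0.945 d, when its rate stood at 0.85 of the rate at half conversion, and at 1.00 d, with starting material down to 10.8%, it held 3.54% of the charge as second substrate.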